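**Assumption:** CID 5282347 is natural (2R,3′E,7′E)-α-tocotrienol, which is what the SMILES encodes. One- and two-carbon organometallics (vinylMgBr, LiC≡CH·EDA, Me3Al) are treated as reagents and listed with SMILES.

## Retrosynthetic overview

1. Target ⇒ TBS ether 21 ⇒ B-alkyl Suzuki–Miyaura disconnection at C2′–C3′: (S)-2-vinylchroman 11 (as its 9-BBN adduct) + (1E,5E)-trienyl iodide 20.
2. Iodide 20 ⇒ two Zr-catalysed alkyne carboaluminations (each sets one E trisubstituted alkene) linked by a Negishi sp3–sp2 coupling with a TMS-homopropargylzinc; built from bromide 12, acetylide and but-3-yn-1-ol.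
3. Vinylchroman 11 ⇒ racemic vinyl carbinol 10, closed by a Pd-catalysed enantioconvergent dehydrative O-allylation that sets C2; 10 comes from trimethylhydroquinone + MVK, then vinylMgBr.
4. Trimethylhydroquinone ⇒ Robinson annulation of 3-pentanone with MVK, Pd-catalysed aerobic dehydrogenation, para-oxidation and reduction.
5. Ring order: carbocycle (→ arene) first; the pyran ring is formed as a racemic ketal (step 5), opened (step 8) and re-formed enantioselectively (step 9).

## Route

### Fragment A: chroman

**Step 1**
Reactants: 1 (3-pentanone), 2 (methyl vinyl ketone)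
Product: 3, (±)-2,3,6-trimethylcyclohex-2-en-1-one
Conditions: KOH (cat.), EtOH, 0 °C (slow addition of 2 to excess 1), then reflux
Reagents that add atoms: none
Why: Robinson annulation; Michael addition of the pentanone enolate to MVK, then aldol condensation of the ethyl-ketone α-CH2 onto the methyl ketone gives the tetrasubstituted enone (the C6 stereocentre is lost in step 2).

**Step 2**
Reactants: 3
Product: 4, 2,3,6-trimethylphenol
Conditions: Pd(TFA)2 (5 mol %), 2-(dimethylamino)pyridine (10 mol %), TsOH (20 mol %), O2 (1 atm), DMSO, 80 °C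
Reagents that add atoms: none
Why: Pd(II)-catalysed aerobic dehydrogenation (α-C–H palladation/β-hydride elimination) gives the 2,5-dienone, which tautomerises to the phenol.

**Step 3**
Reactants: 4
Product: 5, 2,3,5-trimethyl-1,4-benzoquinone
Conditions: salcomine (5 mol %), O2 (1 atm), DMF, rt
Reagents that add atoms: dioxygen, O=O
Why: Co(salen)/O2 phenol oxidation; the phenoxyl radical is oxygenated at the only free para position to give the p-quinone.

**Step 4**
Reactants: 5
Product: 6, 2,3,5-trimethylhydroquinone
Conditions: Na2S2O4, EtOAc/H2O, rt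
Reagents that add atoms: none
Why: dithionite reduction of a quinone to the hydroquinone.

**Step 5**
Reactants: 6, 2 (methyl vinyl ketone)
Product: 7, (±)-2-methoxy-2,5,7,8-tetramethylchroman-6-ol
Conditions: HC(OMe)3, MeOH, cat. H2SO4, 0 °C → rt
Reagents that add atoms: methanol, CO (trimethyl orthoformate, COC(OC)OC, as equivalent OMe source and dehydrating agent)
Why: acid-catalysed Friedel–Crafts conjugate addition of the single free ring position to MVK, then mixed ketalisation by the adjacent OH; this differentiates the two phenolic oxygens.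

**Step 6**
Reactants: 7
Product: 8, (±)-tert-butyl[(2-methoxy-2,5,7,8-tetramethylchroman-6-yl)oxy]dimethylsilane
Conditions: TBSCl, imidazole, DMF, 40 °C
Reagents that add atoms: TBSCl, CC(C)(C)[Si](C)(C)Cl
Why: silylation of the hindered phenol (as for tocopherol TBS ethers); the ketal is inert to base.

**Step 7**
Reactants: 8
Product: 9, (±)-6-[(tert-butyldimethylsilyl)oxy]-2,5,7,8-tetramethylchroman-2-ol (hemiketal, in equilibrium with the open keto-phenol)
Conditions: TsOH·H2O (5 mol %), acetone/H2O 9:1, rt
Reagents that add atoms: water, O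
Why: mild acid hydrolysis of the labile tertiary mixed ketal; the di-ortho-substituted aryl silyl ether survives brief dilute acid.

**Step 8**
Reactants: 9
Product: 10, (±)-4-[(tert-butyldimethylsilyl)oxy]-2-(3-hydroxy-3-methylpent-4-en-1-yl)-3,5,6-trimethylphenol
Conditions: vinylMgBr (3 equiv), THF, 0 °C → rt; sat. NH4Cl (neutral work-up, Et3N-washed silica)
Reagents that add atoms: vinylmagnesium bromide, C=C[Mg]Br
Why: Grignard addition; the deprotonated hemiketal opens to the keto-phenoxide, which takes up vinylMgBr to give the racemic tertiary vinyl carbinol, and acid is avoided so that no racemic ring closure occurs.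

**Step 9**
Reactants: 10
Product: 11, tert-butyldimethyl{[(2S)-2,5,7,8-tetramethyl-2-vinylchroman-6-yl]oxy}silane
Conditions: Pd2(dba)3·CHCl3 (2.5 mol %), (S,S)-DACH-phenyl Trost ligand (7.5 mol %; the mirror-image ligand is used if the first run shows the opposite sense), PhCO2H (20 mol %), 4 Å MS, CH2Cl2 (0.05 M), 25 °C
Reagents that add atoms: none
Why: Proposed new method: Pd-catalysed enantioconvergent dehydrative allylic etherification of a racemic tertiary vinyl carbinol. Benzoic-acid-assisted ionisation of the C–OH bond by Pd(0) gives a 1-methyl-1-alkyl π-allyl-Pd cation and erases the carbinol stereocentre. The diastereomeric π-allyl complexes interconvert by η3–η1–η3 at the CH2 terminus and by reversible benzoate return, and any diene from β-H elimination re-enters by Pd–H addition. The acid keeps the phenol protonated, so C–O closure is slower than this equilibration (Curtin–Hammett). The tethered phenol can only close 6-exo at the substituted terminus (the linear mode would need an 8-membered E-cycloalkene), and does so in the ligand pocket to set C2 as S. Closest known reactions: Trost Pd-catalysed asymmetric allylic alkylation of phenol-tethered (E)-allyl carbonates to 2-methyl-2-vinylchromans, and Pd-catalysed direct substitution of free allylic alcohols.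

### Fragment B: side chain

**Step 10**
Reactants: 12 (5-bromo-2-methylpent-2-ene)
Product: 13, 6-methylhept-5-en-1-yne
Conditions: LiC≡CH·ethylenediamine (1.5 equiv), DMSO, 10 °C → rt
Reagents that add atoms: lithium acetylide–ethylenediamine complex, [Li]C#C.NCCN
Why: SN2 alkylation of acetylide by a primary homoallylic bromide.

**Step 11**
Reactants: 13
Product: 14, (E)-1-iodo-2,6-dimethylhepta-1,5-diene
Conditions: Me3Al (2 equiv), Cp2ZrCl2 (0.25 equiv), CH2Cl2, 0 °C → rt; then I2, THF, −30 → 0 °C
Reagents that add atoms: trimethylaluminium, C[Al](C)C; iodine, II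
Why: Negishi Zr-catalysed carboalumination; syn addition of Me–Al across the terminal alkyne (Me to the internal carbon) and iodinolysis with retention give the E iodide, while the trisubstituted alkene is inert.

**Step 12**
Reactants: 15 (but-3-yn-1-ol)
Product: 16, 4-(trimethylsilyl)but-3-yn-1-ol
Conditions: n-BuLi (2.2 equiv), THF, −78 °C; TMSCl (2.3 equiv); 1 M HCl, rt
Reagents that add atoms: TMSCl, C[Si](C)(C)Cl
Why: C,O-bis-silylation of the dianion followed by selective acidic cleavage of the O–Si bond.

**Step 13**
Reactants: 16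
Product: 17, (4-iodobut-1-yn-1-yl)trimethylsilane
Conditions: PPh3, imidazole, I2, CH2Cl2, 0 °C → rt
Reagents that add atoms: iodine, II
Why: Appel-type iodination of a primary alcohol.

**Step 14**
Reactants: 17, 14
Product: 18, [(5E)-6,10-dimethylundeca-5,9-dien-1-yn-1-yl]trimethylsilane
Conditions: 17, Zn dust (BrCH2CH2Br/TMSCl-activated), LiCl, THF, 40 °C; then 14, Pd(PPh3)4 (3 mol %), THF, rt
Reagents that add atoms: none
Why: Negishi sp3–sp2 cross-coupling; the homopropargylzinc iodide couples with the alkenyl iodide with retention of the E geometry, and the TMS group blocks the alkyne C–H.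

**Step 15**
Reactants: 18
Product: 19, (E)-6,10-dimethylundeca-5,9-dien-1-yne
Conditions: K2CO3, MeOH, rt
Reagents that add atoms: none
Why: methanolytic protodesilylation of the alkynylsilane.

**Step 16**
Reactants: 19
Product: 20, (1E,5E)-1-iodo-2,6,10-trimethylundeca-1,5,9-triene
Conditions: Me3Al (2 equiv), Cp2ZrCl2 (0.5 equiv), CH2Cl2, 0 °C → rt; then I2, THF, −30 → 0 °C
Reagents that add atoms: trimethylaluminium, C[Al](C)C; iodine, II
Why: second Negishi carboalumination/iodinolysis, chemoselective for the terminal alkyne, sets the second E trisubstituted alkene.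

### Union and completion

**Step 17**
Reactants: 11, 20
Product: 21, tert-butyldimethyl({(2R)-2,5,7,8-tetramethyl-2-[(3E,7E)-4,8,12-trimethyltrideca-3,7,11-trien-1-yl]chroman-6-yl}oxy)silane
Conditions: 11, 9-BBN (1.3 equiv), THF, 0 °C → rt; H2O; then 20, PdCl2(dppf) (5 mol %), AsPh3 (10 mol %), Cs2CO3, DMF/THF/H2O, rt, dark
Reagents that add atoms: none
Why: B-alkyl Suzuki–Miyaura coupling; anti-Markovnikov hydroboration of the only monosubstituted alkene gives a primary alkylborane that couples with the alkenyl iodide with retention of E geometry, forming C2′–C3′ without touching C2 (the descriptor changes from S to R only through CIP priorities).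

**Step 18**
Reactants: 21
Product: 22, (2R)-2,5,7,8-tetramethyl-2-[(3E,7E)-4,8,12-trimethyltrideca-3,7,11-trien-1-yl]chroman-6-ol (target)
Conditions: TBAF (1.1 equiv), THF, 0 °C, Ar; AcOH quench
Reagents that add atoms: none
Why: fluoride cleavage of the aryl silyl ether; alkenes and the stereocentre are unaffected.

## Compound list

1 | 3-pentanone | CCC(=O)CC | starting material
2 | methyl vinyl ketone | CC(=O)C=C | starting material
3 | (±)-2,3,6-trimethylcyclohex-2-en-1-one | CC1CCC(C)=C(C)C1=O | intermediate
4 | 2,3,6-trimethylphenol | Cc1ccc(C)c(O)c1C | intermediate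
5 | 2,3,5-trimethyl-1,4-benzoquinone | CC1=CC(=O)C(C)=C(C)C1=O | intermediate
6 | 2,3,5-trimethylhydroquinone | Cc1cc(O)c(C)c(C)c1O | intermediate
7 | (±)-2-methoxy-2,5,7,8-tetramethylchroman-6-ol | COC1(C)CCc2c(C)c(O)c(C)c(C)c2O1 | intermediate
8 | (±)-6-TBSO-2-methoxy-2,5,7,8-tetramethylchroman | COC1(C)CCc2c(C)c(O[Si](C)(C)C(C)(C)C)c(C)c(C)c2O1 | intermediate
9 | (±)-6-TBSO-2,5,7,8-tetramethylchroman-2-ol | CC1(O)CCc2c(C)c(O[Si](C)(C)C(C)(C)C)c(C)c(C)c2O1 | intermediate
10 | (±)-4-TBSO-2-(3-hydroxy-3-methylpent-4-en-1-yl)-3,5,6-trimethylphenol | C=CC(C)(O)CCc1c(C)c(O[Si](C)(C)C(C)(C)C)c(C)c(C)c1O | intermediate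
11 | (S)-6-TBSO-2,5,7,8-tetramethyl-2-vinylchroman | C=C[C@]1(C)CCc2c(C)c(O[Si](C)(C)C(C)(C)C)c(C)c(C)c2O1 | intermediate
12 | 5-bromo-2-methylpent-2-ene | CC(C)=CCCBr | starting material
13 | 6-methylhept-5-en-1-yne | C#CCCC=C(C)C | intermediate
14 | (E)-1-iodo-2,6-dimethylhepta-1,5-diene | I/C=C(C)/CCC=C(C)C | intermediate
15 | but-3-yn-1-ol | C#CCCO | starting material
16 | 4-(trimethylsilyl)but-3-yn-1-ol | C[Si](C)(C)C#CCCO | intermediate
17 | (4-iodobut-1-yn-1-yl)trimethylsilane | C[Si](C)(C)C#CCCI | intermediate
18 | [(5E)-6,10-dimethylundeca-5,9-dien-1-yn-1-yl]trimethylsilane | C[Si](C)(C)C#CCC/C=C(C)/CCC=C(C)C | intermediate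
19 | (E)-6,10-dimethylundeca-5,9-dien-1-yne | C#CCC/C=C(C)/CCC=C(C)C | intermediate
20 | (1E,5E)-1-iodo-2,6,10-trimethylundeca-1,5,9-triene | I/C=C(C)/CC/C=C(C)/CCC=C(C)C | intermediate
21 | (2R,3′E,7′E)-α-tocotrienol TBS ether | CC(C)=CCC/C(C)=C/CC/C(C)=C/CC[C@]1(C)CCc2c(C)c(O[Si](C)(C)C(C)(C)C)c(C)c(C)c2O1 | intermediate
22 | (2R,3′E,7′E)-α-tocotrienol | CC(C)=CCC/C(C)=C/CC/C(C)=C/CC[C@]1(C)CCc2c(C)c(O)c(C)c(C)c2O1 | target

## Step count and risks

Total steps: 18.
Longest linear sequence: 11 (steps 1–9, 17, 18).

**Three steps most likely to fail**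

1. **Step 9 (proposed new Pd enantioconvergent dehydrative etherification).** Risks: sluggish ionisation of the free tertiary alcohol, incomplete syn/anti π-allyl equilibration (lower ee), and re-ionisation of the product aryl allyl ether. The ee of 11 is checked by chiral HPLC and upgraded by chiral SFC if needed.
 Fallback (known chemistry): set C2 by Tietze-type enantioselective Wacker oxypalladation–carbonylation instead of a π-allyl. Methylenate 9 (Ph3P=CH2) to the 2-(3-methylbut-3-enyl)phenol, then Pd(TFA)2/Bn-BOXAX, p-benzoquinone, CO, MeOH to the (S)-chroman-2-ylacetate. LiAlH4, then PPh3/I2, gives the 2-(2-iodoethyl)chroman, whose alkylzinc is Negishi-coupled with 20 in place of step 17.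

2. **Step 17 (B-alkyl Suzuki of a borane next to a quaternary centre with a polyene iodide).** Risks: slow transmetalation, protodeboronation, loss or isomerisation of the iodide.
 Fallback: move the union to C1′–C2′ by sulfone alkylation. Cleave the vinyl group of 11 (OsO4/NaIO4, then NaBH4) to the chroman-2-ylmethanol and make its triflate. Alkylate lithiated (E,E)-farnesyl phenyl sulfone (from 20: t-BuLi/(CH2O)n, PBr3, PhSO2Na), desulfonylate with PdCl2(dppp)/LiBHEt3, then TBAF.

3. **Step 1 (Robinson annulation of an acyclic ketone with MVK).** Risks: MVK polymerisation, bis-alkylation, and the competing aldol mode giving 3-ethyl-4-methylcyclohexenone.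
 Fallback: change the ring disconnection. Michael/aldol condensation of 3-pentanone with crotonaldehyde gives 2,5,6-trimethylcyclohex-2-enone, which the step 2 dehydrogenation converts into the same phenol 4.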